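**Retrosynthetic overview**
- The target, robinetinidol-(4α→8)-dihydrorobinetin, is reached by one global hydrogenolysis (six benzyl ethers, two C–Br) of a protected dimer in which bromine blocks C-6 of both A rings.
- The interflavanyl C4–C8 bond is cut so that both halves are molecules of the same dihydroflavonol monomer. One molecule is reduced at C-4 (flavan-3,4-diol, then A-ring quinone methide); a second molecule is the nucleophile as its 7-phenoxide. This sets C-4 of the upper unit.
- Ring C of both units (O1–C2 bond, C-2 and C-3) comes from one unprotected 2'-hydroxychalcone by a one-flask oxidative chalcone cyclisation, following the chalcone → flavanone → dihydroflavonol logic.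
- The chalcone comes from a Claisen–Schmidt condensation of a bromo-dihydroxyacetophenone with tribenzyloxybenzaldehyde.
- Ring order: rings A and B are bought; ring C is formed once and becomes ring C of the upper and of the lower unit; no ring is formed after the coupling.

Assumption: the target is the single isomer of the given SMILES, upper unit (2R,3S,4S) and lower unit (2R,3R), and both starting materials are taken as catalogue chemicals.

**Step 1**
Reactants: 1 1-(5-bromo-2,4-dihydroxyphenyl)ethan-1-one; 2 3,4,5-tris(benzyloxy)benzaldehyde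
Product: 3 (E)-1-(5-bromo-2,4-dihydroxyphenyl)-3-[3,4,5-tris(benzyloxy)phenyl]prop-2-en-1-one
Conditions: KOH (50% aq., 10 equiv), EtOH/THF, rt, 48 h; then 1 M HCl to pH 3
Reagents that add atoms: none
Why: Claisen–Schmidt (crossed aldol) condensation in which the ketone enolate of 1 adds to the non-enolisable aldehyde 2 and E1cB loss of water gives only the (E)-enone, the product staying open as its phenoxide in strong base, and 2,4-dihydroxyacetophenones are known to condense without phenol protection.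

**Step 2**
Reactants: 3 (E)-1-(5-bromo-2,4-dihydroxyphenyl)-3-[3,4,5-tris(benzyloxy)phenyl]prop-2-en-1-one
Product: 5 (2R,3R)-6-bromo-3,7-dihydroxy-2-[3,4,5-tris(benzyloxy)phenyl]chroman-4-one, via chalcone epoxide 4 (not isolated)
Conditions: 4,5-di-O-acetyl-1,2-O-isopropylidene-β-L-erythro-2,3-hexodiulo-2,6-pyranose (C13H18O8, 30 mol %), KHSO5 (as 2KHSO5·KHSO4·K2SO4, slow addition), NaHCO3, Bu4NHSO4 (cat.), MeCN/aq. Na2H2(edta), 0 °C; then Na2S2O3, PPTS (20 mol %), EtOAc, rt
Reagents that add atoms: potassium peroxymonosulfate, KHSO5, [K+].[O-]S(=O)(=O)OO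
Why: Proposed new method: the chiral dioxirane formed from the ketone catalyst and KHSO5 epoxidises the (E)-enone of the free 2'-hydroxychalcone on one face to give the (αR,βS)-epoxide 4 (this fixes C-3), and mild acid then lets the 2'-OH open the epoxide at the benzylic carbon in a 6-endo fashion with inversion (this closes ring C through the same O1–C2 bond that chalcone isomerase makes and fixes C-2, giving the 2,3-trans product), so that oxa-cyclisation and 3-oxygenation are merged; the closest known reactions are the dimethyldioxirane epoxidation of unprotected 2'-hydroxychalcones with ring closure to trans-3-hydroxyflavanones (the stepwise form of the Algar–Flynn–Oyamada reaction) and the chiral-ketone (dioxirane) epoxidation of cinnamates and chalcones.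

**Step 3**
Reactants: 5 (2R,3R)-6-bromo-3,7-dihydroxy-2-[3,4,5-tris(benzyloxy)phenyl]chroman-4-one (two molecules end up in the product: this one is reduced in the flask and becomes the upper unit; the second, entered on the reagent line below, is the nucleophile and becomes the lower unit)
Product: 8 (2R,3R)-6-bromo-8-{(2R,3S,4S)-6-bromo-3,7-dihydroxy-2-[3,4,5-tris(benzyloxy)phenyl]chroman-4-yl}-3,7-dihydroxy-2-[3,4,5-tris(benzyloxy)phenyl]chroman-4-one, via flavan-3,4-diol 6 (not isolated), via quinone methide 7 (not isolated)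
Conditions: 5 (1 equiv), NaBH4 (2 equiv), THF/EtOH, 0 °C → rt, then acetone to destroy residual hydride; then add 5 (3 equiv), THF/aq. NaH2PO4–Na2HPO4 (pH 7), Ar, 45 °C, 24 h; excess 5 recovered by chromatography
Reagents that add atoms: second molecule of compound 5, (2R,3R)-6-bromo-3,7-dihydroxy-2-[3,4,5-tris(benzyloxy)phenyl]chroman-4-one, O=C1c2cc(Br)c(O)cc2O[C@H](c2cc(OCc3ccccc3)c(OCc3ccccc3)c(OCc3ccccc3)c2)[C@H]1O
Why: NaBH4 reduction of the C-4 ketone of the first molecule of 5 (the chemical counterpart of dihydroflavonol 4-reductase) gives the labile diol 6, whose 7-phenoxide expels the benzylic 4-OH as water to give the neutral para-quinone methide 7, which does not react with the benzyl-protected B rings and is captured by the phenoxide of the second, unreduced molecule of 5 (the most acidic phenol present, para-acyl and ortho-bromo) at C-8, its only free ortho carbon, from the face anti to the 3-OH so that the new C-4 centre is 4α (3,4-trans, 4S), this being the quinone methide C-alkylation of a phenoxide known from base-mediated proanthocyanidin couplings.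

**Step 4**
Reactants: 8 (2R,3R)-6-bromo-8-{(2R,3S,4S)-6-bromo-3,7-dihydroxy-2-[3,4,5-tris(benzyloxy)phenyl]chroman-4-yl}-3,7-dihydroxy-2-[3,4,5-tris(benzyloxy)phenyl]chroman-4-one
Product: 9 (2R,3R)-8-[(2R,3S,4S)-3,7-dihydroxy-2-(3,4,5-trihydroxyphenyl)chroman-4-yl]-3,7-dihydroxy-2-(3,4,5-trihydroxyphenyl)chroman-4-one
Conditions: H2 (1 atm), Pd(OH)2/C, NaOAc (2.5 equiv), THF/MeOH, rt; Sephadex LH-20
Reagents that add atoms: none
Why: Catalytic hydrogenolysis in which palladium cleaves the six benzyl ethers and, with NaOAc taking up the HBr, hydrodebrominates both A rings in the same operation, while the ketone, the diaryl-methine C-4 and all five stereocentres are untouched, so no stereocentre is formed or lost.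

**Compound list**
1 | 1-(5-bromo-2,4-dihydroxyphenyl)ethan-1-one | CC(=O)c1cc(Br)c(O)cc1O | starting material
2 | 3,4,5-tris(benzyloxy)benzaldehyde | O=Cc1cc(OCc2ccccc2)c(OCc2ccccc2)c(OCc2ccccc2)c1 | starting material
3 | (E)-1-(5-bromo-2,4-dihydroxyphenyl)-3-[3,4,5-tris(benzyloxy)phenyl]prop-2-en-1-one | O=C(/C=C/c1cc(OCc2ccccc2)c(OCc2ccccc2)c(OCc2ccccc2)c1)c1cc(Br)c(O)cc1O | intermediate
4 | (5-bromo-2,4-dihydroxyphenyl){(2R,3S)-3-[3,4,5-tris(benzyloxy)phenyl]oxiran-2-yl}methanone (trans epoxide, αR,βS) | O=C([C@@H]1O[C@H]1c2cc(OCc3ccccc3)c(OCc3ccccc3)c(OCc3ccccc3)c2)c4cc(Br)c(O)cc4O | intermediate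
5 | (2R,3R)-6-bromo-3,7-dihydroxy-2-[3,4,5-tris(benzyloxy)phenyl]chroman-4-one (2,3-trans) | O=C1c2cc(Br)c(O)cc2O[C@H](c2cc(OCc3ccccc3)c(OCc3ccccc3)c(OCc3ccccc3)c2)[C@H]1O | intermediate
6 | (2R,3S,4R)-6-bromo-2-[3,4,5-tris(benzyloxy)phenyl]chromane-3,4,7-triol (2,3-trans-3,4-trans; the C-4 configuration is lost in the next event) | O[C@@H]1c2cc(Br)c(O)cc2O[C@H](c2cc(OCc3ccccc3)c(OCc3ccccc3)c(OCc3ccccc3)c2)[C@H]1O | intermediate
7 | (2R,3S)-6-bromo-3-hydroxy-2-[3,4,5-tris(benzyloxy)phenyl]-2,3-dihydro-7H-chromen-7-one (A-ring para-quinone methide, C4=C4a) | O=C1C=C2O[C@H](c3cc(OCc4ccccc4)c(OCc4ccccc4)c(OCc4ccccc4)c3)[C@@H](O)C=C2C=C1Br | intermediate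
8 | (2R,3R)-6-bromo-8-{(2R,3S,4S)-6-bromo-3,7-dihydroxy-2-[3,4,5-tris(benzyloxy)phenyl]chroman-4-yl}-3,7-dihydroxy-2-[3,4,5-tris(benzyloxy)phenyl]chroman-4-one | O=C1c2cc(Br)c(O)c([C@@H]3c4cc(Br)c(O)cc4O[C@H](c4cc(OCc5ccccc5)c(OCc5ccccc5)c(OCc5ccccc5)c4)[C@H]3O)c2O[C@H](c2cc(OCc3ccccc3)c(OCc3ccccc3)c(OCc3ccccc3)c2)[C@H]1O | intermediate
9 | (2R,3R)-8-[(2R,3S,4S)-3,7-dihydroxy-2-(3,4,5-trihydroxyphenyl)chroman-4-yl]-3,7-dihydroxy-2-(3,4,5-trihydroxyphenyl)chroman-4-one | O=C1c2ccc(O)c([C@@H]3c4ccc(O)cc4O[C@H](c4cc(O)c(O)c(O)c4)[C@H]3O)c2O[C@H](c2cc(O)c(O)c(O)c2)[C@H]1O | target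

**Totals**
Total step count: 4. Longest linear sequence: 4 steps (1 → 3 → 5 → 8 → 9).

**Steps most likely to fail**

Step 2. The enone is a slow substrate for a dioxirane, the ionised 4'-phenol and the benzyl ethers may be over-oxidised, and an SN1-like opening of the electron-rich epoxide would give some 2,3-cis epimer. The sense of induction is inferred from cinnamates, where the D-fructose series gives the opposite epoxide, so the L-series ketone (from L-sorbose) is specified and must be checked. Any minor enantiomer of 5 ends largely in diastereomeric dimers after step 3, which raises the optical purity of 8.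

The fallback sets out from 1 and 2 and uses the stepwise protected-epoxide sequence. Acetophenone 1 is protected (MOMCl, NaH, DMF) as 1-[5-bromo-2,4-bis(methoxymethoxy)phenyl]ethan-1-one F1. Claisen–Schmidt condensation with 2 (KOH, EtOH) gives (E)-1-[5-bromo-2,4-bis(methoxymethoxy)phenyl]-3-[3,4,5-tris(benzyloxy)phenyl]prop-2-en-1-one F2. Juliá–Colonna epoxidation (poly-L-leucine, CO(NH2)2·H2O2, DBU, THF) gives [5-bromo-2,4-bis(methoxymethoxy)phenyl]{(2R,3S)-3-[3,4,5-tris(benzyloxy)phenyl]oxiran-2-yl}methanone F3. HCl in MeOH/THF removes both methoxymethyl groups, releasing epoxide 4, which closes to 5; the fallback rejoins the route at 5.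

Step 3. Diol 6 may self-condense through its own C-8 phenoxide (hence the three-fold excess of the more acidic 5). Quinone methide 7 may lose H-3 to give a flav-3-en-3-ol or flavan-3-one. Some 4β epimer is expected and has to be removed by chromatography. The hindered C-8 of 5 may react too slowly.

The fallback sets out from 5 and 1 and closes ring C of the lower unit last. Compound 5 is reduced and ionised as before (6, 7), but the quinone methide is trapped by the phenoxide of the small, cheap acetophenone 1 (10 equiv), whose only free carbon between the two oxygens is C-3. This gives 1-{5-bromo-3-[(2R,3S,4S)-6-bromo-3,7-dihydroxy-2-[3,4,5-tris(benzyloxy)phenyl]chroman-4-yl]-2,4-dihydroxyphenyl}ethan-1-one F4. Claisen–Schmidt condensation of F4 with 2 (KOH, EtOH/THF) gives (E)-1-{5-bromo-3-[(2R,3S,4S)-6-bromo-3,7-dihydroxy-2-[3,4,5-tris(benzyloxy)phenyl]chroman-4-yl]-2,4-dihydroxyphenyl}-3-[3,4,5-tris(benzyloxy)phenyl]prop-2-en-1-one F5. The dioxirane epoxidation and ring closure of step 2, now under catalyst control on F5, delivers 8, where the route is rejoined.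

Step 4. Eight C–O and C–Br bonds must be cleaved on a polyphenol. Risks are incomplete hydrodebromination, slow reduction of the C-4 ketone or of the benzylic C2–O1 bonds, and air oxidation of the pyrogallol rings on work-up.

The fallback sets out from 8 and separates the two events. BCl3 with pentamethylbenzene (CH2Cl2, −78 °C) removes the six benzyl groups without touching C–Br or the ketone. This gives (2R,3R)-6-bromo-8-[(2R,3S,4S)-6-bromo-3,7-dihydroxy-2-(3,4,5-trihydroxyphenyl)chroman-4-yl]-3,7-dihydroxy-2-(3,4,5-trihydroxyphenyl)chroman-4-one F6. The two bromines are then removed by transfer hydrogenolysis (Pd/C, HCO2NH4, MeOH, rt) to give 9, where the route is rejoined.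

**Further compounds**
F1 | step 2 | 1-[5-bromo-2,4-bis(methoxymethoxy)phenyl]ethan-1-one | CC(=O)c1cc(Br)c(OCOC)cc1OCOC
F2 | step 2 | (E)-1-[5-bromo-2,4-bis(methoxymethoxy)phenyl]-3-[3,4,5-tris(benzyloxy)phenyl]prop-2-en-1-one | O=C(/C=C/c1cc(OCc2ccccc2)c(OCc2ccccc2)c(OCc2ccccc2)c1)c1cc(Br)c(OCOC)cc1OCOC
F3 | step 2 | [5-bromo-2,4-bis(methoxymethoxy)phenyl]{(2R,3S)-3-[3,4,5-tris(benzyloxy)phenyl]oxiran-2-yl}methanone | O=C([C@@H]1O[C@H]1c2cc(OCc3ccccc3)c(OCc3ccccc3)c(OCc3ccccc3)c2)c4cc(Br)c(OCOC)cc4OCOC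
F4 | step 3 | 1-{5-bromo-3-[(2R,3S,4S)-6-bromo-3,7-dihydroxy-2-[3,4,5-tris(benzyloxy)phenyl]chroman-4-yl]-2,4-dihydroxyphenyl}ethan-1-one | CC(=O)c1cc(Br)c(O)c([C@@H]2c3cc(Br)c(O)cc3O[C@H](c3cc(OCc4ccccc4)c(OCc4ccccc4)c(OCc4ccccc4)c3)[C@H]2O)c1O
F5 | step 3 | (E)-1-{5-bromo-3-[(2R,3S,4S)-6-bromo-3,7-dihydroxy-2-[3,4,5-tris(benzyloxy)phenyl]chroman-4-yl]-2,4-dihydroxyphenyl}-3-[3,4,5-tris(benzyloxy)phenyl]prop-2-en-1-one | O=C(/C=C/c1cc(OCc2ccccc2)c(OCc2ccccc2)c(OCc2ccccc2)c1)c1cc(Br)c(O)c([C@@H]2c3cc(Br)c(O)cc3O[C@H](c3cc(OCc4ccccc4)c(OCc4ccccc4)c(OCc4ccccc4)c3)[C@H]2O)c1O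
F6 | step 4 | (2R,3R)-6-bromo-8-[(2R,3S,4S)-6-bromo-3,7-dihydroxy-2-(3,4,5-trihydroxyphenyl)chroman-4-yl]-3,7-dihydroxy-2-(3,4,5-trihydroxyphenyl)chroman-4-one | O=C1c2cc(Br)c(O)c([C@@H]3c4cc(Br)c(O)cc4O[C@H](c4cc(O)c(O)c(O)c4)[C@H]3O)c2O[C@H](c2cc(O)c(O)c(O)c2)[C@H]1O
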